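**Retrosynthetic overview**

- Feature: in the chroman (benzene ring fused to the dihydropyran ring O1–C2–C3–C4–C4a–C8a) the adjacent arene carbons C4a and C5 carry the two carbon substituents, C4 and the formyl carbon, and sit between the oxygen-bearing carbons C8a and C6. These two carbons are treated as the two ends of an aryne.
- Last disconnection: the C6 hydroxyl is masked as its methoxymethyl (MOM) ether. Key disconnection: C4–C4a and C5–CHO are made in one flask from a fluoroaryl tertiary-alkyl ether iodide and DMF. The dihydropyran ring is the only ring formed; the benzene ring is bought.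
- The iodide comes from a tertiary allylic aryl ether (vinyl to CH2CH2I by hydroboration, oxidation, iodination). The ether comes from a branched, enantioselective palladium-catalysed O-allylation of a phenol with geranylgeranyl methyl carbonate, which sets C2.
- The phenol, 2-fluoro-4-(methoxymethoxy)-6-methylphenol, comes from 2-fluoro-6-methylphenol by para oxidation, reduction and selective protection.

Key step: step 7

Assumption (chemistry): the (R,R) enantiomer of the diphosphine is taken to give the (R) ether from the (E)-carbonate in step 4. The sense of induction is to be checked on the first run (chiral HPLC of alcohol 10 against a racemate), and the (S,S) ligand is used instead if it proves opposite.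

**Route**

Step 1
Reactants: 1 2-fluoro-6-methylphenol
Product: 3 2-fluoro-6-methylbenzene-1,4-diol, via 2-fluoro-6-methyl-1,4-benzoquinone 2 (not isolated)
Conditions: (KSO3)2NO (2.2 equiv), KH2PO4, H2O/acetone, 0 °C → rt; EtOAc extract shaken with aq Na2S2O4, rt
Reagents that add atoms: potassium nitrosodisulfonate, [K+].[K+].[O]N(S(=O)(=O)[O-])S(=O)(=O)[O-]
Why: Teuber oxidation, in which the nitrosodisulfonate radical abstracts the phenolic hydrogen and a second equivalent couples at the only free para position (both ortho positions are blocked by F and CH3) to give the para-quinone, which dithionite then reduces to the hydroquinone without touching the C–F bond.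

Step 2
Reactants: 3 2-fluoro-6-methylbenzene-1,4-diol
Product: 5 2-fluoro-4-(methoxymethoxy)-6-methylphenol, via disodium hydroquinone dianion 4 (not isolated)
Conditions: NaH (2.1 equiv), THF/DMF, 0 °C, Ar; MOMCl (1.0 equiv), −40 → 0 °C; aq NH4Cl
Reagents that add atoms: chloromethyl methyl ether, COCCl
Why: Williamson-type O-alkylation of the dianion, in which the C4 oxide (two ortho hydrogens, no adjacent fluorine) is the more basic and less hindered nucleophile, so one equivalent of MOMCl should react there and leave the C1 hydroxyl between F and CH3 free; the regiochemistry is to be confirmed by NOE between OCH2O and both arene hydrogens.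

Step 3
Reactants: 6 (2E,6E,10E)-geranylgeraniol
Product: 7 (2E,6E,10E)-geranylgeranyl methyl carbonate
Conditions: ClCO2Me, pyridine, CH2Cl2, 0 °C
Reagents that add atoms: methyl chloroformate, COC(=O)Cl
Why: Acylation of a primary allylic alcohol by a chloroformate under pyridine catalysis, which leaves the four trisubstituted alkenes and their (E) geometry untouched.

Step 4
Reactants: 5 2-fluoro-4-(methoxymethoxy)-6-methylphenol; 7 (2E,6E,10E)-geranylgeranyl methyl carbonate (1.2 equiv)
Product: 8 (3R,6E,10E)-3-[2-fluoro-4-(methoxymethoxy)-6-methylphenoxy]-3,7,11,15-tetramethylhexadeca-1,6,10,14-tetraene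
Conditions: Pd2(dba)3·CHCl3 (2 mol %), (1R,2R)-N,N'-bis[2-(diphenylphosphino)benzoyl]cyclohexane-1,2-diamine (6 mol %), CH2Cl2, 0 °C → rt, Ar
Reagents that add atoms: none
Why: Tsuji–Trost asymmetric allylic O-alkylation, in which zerovalent palladium ionises the carbonate to a 1,1-disubstituted π-allyl complex with loss of CO2, the methoxide formed deprotonates the phenol, and the phenoxide attacks the more substituted allyl terminus inside the chiral pocket of the diphosphine, which selects one enantiotopic face and so sets the (R) quaternary carbon (the later C2); both ortho positions and the para position of the aryl ether are occupied, so the product has no productive aromatic Claisen path.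

Step 5
Reactants: 8 (3R,6E,10E)-3-[2-fluoro-4-(methoxymethoxy)-6-methylphenoxy]-3,7,11,15-tetramethylhexadeca-1,6,10,14-tetraene
Product: 10 (3R,6E,10E)-3-[2-fluoro-4-(methoxymethoxy)-6-methylphenoxy]-3,7,11,15-tetramethylhexadeca-6,10,14-trien-1-ol, via B-alkyl-9-BBN adduct 9 (not isolated)
Conditions: 9-BBN (1.3 equiv), THF, 0 °C → rt; then NaOH (3 M), H2O2 (30%), 0 °C → rt
Reagents that add atoms: hydrogen peroxide, OO
Why: Hydroboration–oxidation, in which 9-BBN adds in the anti-Markovnikov sense to the monosubstituted vinyl group much faster than to the trisubstituted alkenes, and alkaline peroxide replaces boron by hydroxyl without touching the MOM ether, the aryl fluoride or the quaternary stereocenter.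

Step 6
Reactants: 10 (3R,6E,10E)-3-[2-fluoro-4-(methoxymethoxy)-6-methylphenoxy]-3,7,11,15-tetramethylhexadeca-6,10,14-trien-1-ol
Product: 11 (3R,6E,10E)-3-[2-fluoro-4-(methoxymethoxy)-6-methylphenoxy]-1-iodo-3,7,11,15-tetramethylhexadeca-6,10,14-triene
Conditions: I2, PPh3, imidazole, CH2Cl2, 0 °C → rt, dark
Reagents that add atoms: iodine, [I][I]
Why: Appel-type iodination, in which the primary alcohol is activated as an alkoxyphosphonium ion and displaced by iodide in an SN2 reaction under buffered conditions that spare the tertiary aryl ether, the MOM group and the triene.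

Step 7
Reactants: 11 (3R,6E,10E)-3-[2-fluoro-4-(methoxymethoxy)-6-methylphenoxy]-1-iodo-3,7,11,15-tetramethylhexadeca-6,10,14-triene; 12 N,N-dimethylformamide (5 equiv)
Product: 18 (2R)-6-(methoxymethoxy)-2,8-dimethyl-2-[(3E,7E)-4,8,12-trimethyltrideca-3,7,11-trien-1-yl]-3,4-dihydro-2H-chromene-5-carbaldehyde, via alkyllithium 13 (not isolated), via aryl-alkyl dilithium species 14 (not isolated), via aryne 15 (not isolated), via 5-lithiochroman 16 (not isolated), via lithium hemiaminal alkoxide 17 (not isolated)
Conditions: t-BuLi (3.3 equiv), Et2O/pentane, −78 °C; THF, −78 → −20 °C; 12, −78 → 0 °C; H2O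
Reagents that add atoms: none
Why: Two equivalents of t-BuLi convert the primary iodide into alkyllithium 13 by iodine–lithium exchange, which outruns any deprotonation, and the third removes the only arene hydrogen ortho to fluorine, which is also ortho to the coordinating MOM ether (14); on warming LiF is lost and aryne 15 forms across the former C–F carbon and its lithiated neighbour. The tethered primary carbanion adds in the plane of the aryne to the former C–F carbon (C4a) in a 6-exo-dig closure that forms the dihydropyran ring and leaves aryllithium 16 at C5, which DMF converts into hemiaminal alkoxide 17 and, on hydrolysis, the aldehyde. The closest known reaction type is the anionic cyclisation of aryne-tethered organolithiums generated from fluoroarenes, followed by electrophilic trapping of the new aryllithium, which is established for carbon tethers carrying alkyllithiums and for aryl ether tethers carrying vinyl- and aryllithiums. No stereocenter is formed, because the C2–O1 bond and the four substituents of C2 are spectators, so the configuration set in step 4 is carried through unchanged. The step needs one site of arene lithiation (secured by the single hydrogen between F and OMOM), one regiochemistry of addition to the aryne (the three-atom tether can reach only C4a, since attack at C5 would give a meta-bridged ring, and the anion ends next to the chelating MOM oxygen) and ring closure ahead of intermolecular addition of t-BuLi (secured by the small excess of t-BuLi and the intramolecular nature of the closure). The tertiary carbon that bears the aryloxy group also disfavours loss of the carbanion by 1,3-elimination of aryloxide, and the cold basic medium spares the acid-labile triene.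

Step 8
Reactants: 18 (2R)-6-(methoxymethoxy)-2,8-dimethyl-2-[(3E,7E)-4,8,12-trimethyltrideca-3,7,11-trien-1-yl]-3,4-dihydro-2H-chromene-5-carbaldehyde
Product: 19 (2R)-6-hydroxy-2,8-dimethyl-2-[(3E,7E)-4,8,12-trimethyltrideca-3,7,11-trien-1-yl]-3,4-dihydro-2H-chromene-5-carbaldehyde
Conditions: HCl (0.5 M) in MeOH/THF, 0 °C → rt, Ar
Reagents that add atoms: none
Why: Acid-catalysed transacetalisation of the aryl MOM ether to dimethoxymethane, in which the departing phenol is held by a hydrogen bond to the ortho formyl group so that dilute acid at room temperature should suffice, conditions under which the trisubstituted alkenes and the chroman ether are not expected to react; a thiol scavenger is avoided because it could turn the aldehyde into a dithioacetal.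

**Compound list**

1 | 2-fluoro-6-methylphenol | Cc1cccc(F)c1O | starting material
2 | 2-fluoro-6-methyl-1,4-benzoquinone | CC1=CC(=O)C=C(F)C1=O | intermediate
3 | 2-fluoro-6-methylbenzene-1,4-diol | Cc1cc(O)cc(F)c1O | intermediate
4 | disodium 2-fluoro-6-methylbenzene-1,4-diolate | Cc1cc([O-])cc(F)c1[O-].[Na+].[Na+] | intermediate
5 | 2-fluoro-4-(methoxymethoxy)-6-methylphenol | Cc1cc(OCOC)cc(F)c1O | intermediate
6 | (2E,6E,10E)-geranylgeraniol | CC(C)=CCC/C(C)=C/CC/C(C)=C/CC/C(C)=C/CO | starting material
7 | (2E,6E,10E)-geranylgeranyl methyl carbonate | CC(C)=CCC/C(C)=C/CC/C(C)=C/CC/C(C)=C/COC(=O)OC | intermediate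
8 | (3R,6E,10E)-3-[2-fluoro-4-(methoxymethoxy)-6-methylphenoxy]-3,7,11,15-tetramethylhexadeca-1,6,10,14-tetraene | CC(C)=CCC/C(C)=C/CC/C(C)=C/CC[C@](Oc1c(C)cc(OCOC)cc1F)(C)C=C | intermediate
9 | B-alkyl-9-BBN adduct of 8 (boron on C1) | CC(C)=CCC/C(C)=C/CC/C(C)=C/CC[C@](Oc1c(C)cc(OCOC)cc1F)(C)CCB1C2CCCC1CCC2 | intermediate
10 | (3R,6E,10E)-3-[2-fluoro-4-(methoxymethoxy)-6-methylphenoxy]-3,7,11,15-tetramethylhexadeca-6,10,14-trien-1-ol | CC(C)=CCC/C(C)=C/CC/C(C)=C/CC[C@](Oc1c(C)cc(OCOC)cc1F)(C)CCO | intermediate
11 | (3R,6E,10E)-3-[2-fluoro-4-(methoxymethoxy)-6-methylphenoxy]-1-iodo-3,7,11,15-tetramethylhexadeca-6,10,14-triene | CC(C)=CCC/C(C)=C/CC/C(C)=C/CC[C@](Oc1c(C)cc(OCOC)cc1F)(C)CCI | intermediate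
12 | N,N-dimethylformamide | CN(C)C=O | starting material
13 | primary alkyllithium from 11 (C1–Li) | CC(C)=CCC/C(C)=C/CC/C(C)=C/CC[C@](Oc1c(C)cc(OCOC)cc1F)(C)CC[Li] | intermediate
14 | dilithium species (C1–Li and arene C–Li between F and OMOM) | CC(C)=CCC/C(C)=C/CC/C(C)=C/CC[C@](Oc1c(C)cc(OCOC)c([Li])c1F)(C)CC[Li] | intermediate
15 | aryne carrying the tethered alkyllithium | CC(C)=CCC/C(C)=C/CC/C(C)=C/CC[C@](OC1=C(C)C=C(OCOC)C#C1)(C)CC[Li] | intermediate
16 | (2R)-5-lithio-6-(methoxymethoxy)-2,8-dimethyl-2-[(3E,7E)-4,8,12-trimethyltrideca-3,7,11-trienyl]chroman | CC(C)=CCC/C(C)=C/CC/C(C)=C/CC[C@]1(C)CCc2c([Li])c(OCOC)cc(C)c2O1 | intermediate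
17 | lithium α-(dimethylamino)alkoxide at C5 (DMF adduct of 16) | CC(C)=CCC/C(C)=C/CC/C(C)=C/CC[C@]1(C)CCc2c(C(O[Li])N(C)C)c(OCOC)cc(C)c2O1 | intermediate
18 | (2R)-6-(methoxymethoxy)-2,8-dimethyl-2-[(3E,7E)-4,8,12-trimethyltrideca-3,7,11-trien-1-yl]-3,4-dihydro-2H-chromene-5-carbaldehyde | CC(C)=CCC/C(C)=C/CC/C(C)=C/CC[C@]1(C)CCc2c(C=O)c(OCOC)cc(C)c2O1 | intermediate
19 | (2R)-6-hydroxy-2,8-dimethyl-2-[(3E,7E)-4,8,12-trimethyltrideca-3,7,11-trien-1-yl]-3,4-dihydro-2H-chromene-5-carbaldehyde | CC(C)=CCC/C(C)=C/CC/C(C)=C/CC[C@]1(C)CCc2c(C=O)c(O)cc(C)c2O1 | target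

**Step count**

Total: 8 steps. Longest linear sequence: 7 steps (steps 1, 2, 4, 5, 6, 7, 8 from 2-fluoro-6-methylphenol).

**Steps most likely to fail and fallbacks**

First, step 7.
- What may go wrong: the primary alkyllithium may be consumed before the aryne appears, by proton transfer from a second arene or from the arene methyl group, or by 1,3-elimination of aryloxide. Residual t-BuLi may also add to the aryne, so that ring closure and formylation do not both take place.
- Fallback: it makes the C4–C4a bond by an intramolecular B-alkyl Suzuki–Miyaura coupling at an aryl bromide and the formyl group by ortho-formylation of the free phenol. It sets out from carbonate 7 and comes back to the route at target 19.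
- 2-Bromo-6-methylphenol F1 would be oxidised with (KSO3)2NO to 2-bromo-6-methyl-1,4-benzoquinone F2 and reduced with Na2S2O4 to 2-bromo-6-methylbenzene-1,4-diol F3.
- Silylation at the unhindered hydroxyl (i-Pr3SiCl, imidazole, DMF) would give 2-bromo-6-methyl-4-(triisopropylsilyloxy)phenol F4.
- O-Allylation with 7 under the conditions of step 4 would give (3R,6E,10E)-3-[2-bromo-6-methyl-4-(triisopropylsilyloxy)phenoxy]-3,7,11,15-tetramethylhexadeca-1,6,10,14-tetraene F5.
- 9-BBN in THF would give the B-alkyl-9-BBN adduct of the bromoaryl ether F6, which without isolation would be coupled (Pd(dppf)Cl2, aq K3PO4, THF/DMF, 60 °C) to (R)-6-O-triisopropylsilyl-δ-tocotrienol F7.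
- Bu4NF in THF would free (R)-δ-tocotrienol F8.
- MgCl2, Et3N and paraformaldehyde in MeCN at reflux would formylate ortho to the phenol, by preference at C5 (the position next to the fused dihydropyran ring, which is the more reactive one in electrophilic substitution of 8-methyl-6-hydroxychromans), to give 19. Any C7 isomer would have to be removed by chromatography.

Second, step 4.
- What may go wrong: the phenol is substituted at both ortho positions, so attack at the tertiary allyl terminus may be slow, facial discrimination may be poor, and zerovalent palladium may re-ionise the tertiary allylic aryl ether with drift to the linear ether.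
- Fallback: it takes the stereocenter from a Sharpless asymmetric epoxidation and forms the tertiary aryl ether by an oxidation–reduction condensation with inversion. It sets out from 6 and 5 and comes back to the route at alcohol 10.
- Epoxidation of 6 (Ti(OiPr)4, L-(+)-diethyl tartrate, t-BuOOH, 4 Å molecular sieves, CH2Cl2, −20 °C) would give (2S,3S)-2,3-epoxygeranylgeraniol F9.
- NaAlH2(OCH2CH2OCH3)2 in THF would open the epoxide at C2 to (3S,6E,10E)-3,7,11,15-tetramethylhexadeca-6,10,14-triene-1,3-diol F10.
- t-BuMe2SiCl and imidazole would protect the primary hydroxyl to give (3S,6E,10E)-1-(tert-butyldimethylsilyloxy)-3,7,11,15-tetramethylhexadeca-6,10,14-trien-3-ol F11.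
- n-BuLi would give the lithium alkoxide of the silyl ether F12, and Ph2PCl the tertiary alkyl diphenylphosphinite F13.
- With phenol 5 and 2,6-dimethyl-1,4-benzoquinone in CH2Cl2 the phosphinite would undergo Mukaiyama oxidation–reduction condensation with inversion at the tertiary carbon to give the tert-butyldimethylsilyl ether of 10 F14.
- Bu4NF would then give 10.

Third, step 2.
- What may go wrong: alkylation may occur at the hindered oxygen or at both oxygens, giving the regioisomeric or the bis-MOM ether, and the dianion may be oxidised by air.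
- Fallback: the two oxygens are told apart by construction. It sets out from 1 and comes back to the route at phenol 5.
- NBS in MeCN at 0 °C would brominate para to the hydroxyl to give 4-bromo-2-fluoro-6-methylphenol F15.
- BnBr and K2CO3 in DMF would give 2-(benzyloxy)-5-bromo-1-fluoro-3-methylbenzene F16.
- Palladium-catalysed hydroxylation (Pd2(dba)3, 2-di-tert-butylphosphino-2',4',6'-triisopropylbiphenyl, KOH, dioxane/H2O, 100 °C) would give 4-(benzyloxy)-3-fluoro-5-methylphenol F17.
- MOMCl and i-Pr2NEt in CH2Cl2 would give 2-(benzyloxy)-1-fluoro-5-(methoxymethoxy)-3-methylbenzene F18.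
- Hydrogenolysis (H2, Pd/C, EtOAc) would give 5.

**Further compounds**

F1 | step 7 | 2-bromo-6-methylphenol | Cc1cccc(Br)c1O
F2 | step 7 | 2-bromo-6-methyl-1,4-benzoquinone | CC1=CC(=O)C=C(Br)C1=O
F3 | step 7 | 2-bromo-6-methylbenzene-1,4-diol | Cc1cc(O)cc(Br)c1O
F4 | step 7 | 2-bromo-6-methyl-4-(triisopropylsilyloxy)phenol | Cc1cc(O[Si](C(C)C)(C(C)C)C(C)C)cc(Br)c1O
F5 | step 7 | (3R,6E,10E)-3-[2-bromo-6-methyl-4-(triisopropylsilyloxy)phenoxy]-3,7,11,15-tetramethylhexadeca-1,6,10,14-tetraene | CC(C)=CCC/C(C)=C/CC/C(C)=C/CC[C@](Oc1c(C)cc(O[Si](C(C)C)(C(C)C)C(C)C)cc1Br)(C)C=C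
F6 | step 7 | B-alkyl-9-BBN adduct of the bromoaryl ether | CC(C)=CCC/C(C)=C/CC/C(C)=C/CC[C@](Oc1c(C)cc(O[Si](C(C)C)(C(C)C)C(C)C)cc1Br)(C)CCB1C2CCCC1CCC2
F7 | step 7 | (R)-6-O-triisopropylsilyl-δ-tocotrienol | CC(C)=CCC/C(C)=C/CC/C(C)=C/CC[C@]1(C)CCc2cc(O[Si](C(C)C)(C(C)C)C(C)C)cc(C)c2O1
F8 | step 7 | (R)-δ-tocotrienol | CC(C)=CCC/C(C)=C/CC/C(C)=C/CC[C@]1(C)CCc2cc(O)cc(C)c2O1
F9 | step 4 | (2S,3S)-2,3-epoxygeranylgeraniol | CC(C)=CCC/C(C)=C/CC/C(C)=C/CC[C@@](O1)(C)[C@@H]1CO
F10 | step 4 | (3S,6E,10E)-3,7,11,15-tetramethylhexadeca-6,10,14-triene-1,3-diol | CC(C)=CCC/C(C)=C/CC/C(C)=C/CC[C@@](O)(C)CCO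
F11 | step 4 | (3S,6E,10E)-1-(tert-butyldimethylsilyloxy)-3,7,11,15-tetramethylhexadeca-6,10,14-trien-3-ol | CC(C)=CCC/C(C)=C/CC/C(C)=C/CC[C@@](O)(C)CCO[Si](C)(C)C(C)(C)C
F12 | step 4 | lithium alkoxide of the silyl ether | CC(C)=CCC/C(C)=C/CC/C(C)=C/CC[C@@](O[Li])(C)CCO[Si](C)(C)C(C)(C)C
F13 | step 4 | tertiary alkyl diphenylphosphinite | CC(C)=CCC/C(C)=C/CC/C(C)=C/CC[C@@](OP(c1ccccc1)c1ccccc1)(C)CCO[Si](C)(C)C(C)(C)C
F14 | step 4 | tert-butyldimethylsilyl ether of 10 | CC(C)=CCC/C(C)=C/CC/C(C)=C/CC[C@](Oc1c(C)cc(OCOC)cc1F)(C)CCO[Si](C)(C)C(C)(C)C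
F15 | step 2 | 4-bromo-2-fluoro-6-methylphenol | Cc1cc(Br)cc(F)c1O
F16 | step 2 | 2-(benzyloxy)-5-bromo-1-fluoro-3-methylbenzene | Cc1cc(Br)cc(F)c1OCc1ccccc1
F17 | step 2 | 4-(benzyloxy)-3-fluoro-5-methylphenol | Cc1cc(O)cc(F)c1OCc1ccccc1
F18 | step 2 | 2-(benzyloxy)-1-fluoro-5-(methoxymethoxy)-3-methylbenzene | Cc1cc(OCOC)cc(F)c1OCc1ccccc1
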